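The twelve-membered ring is opened at both C4–C15 bonds. This gives two identical lindenane halves, each with a C4 dienyl triflate and a C11 iodomethyl group, which are rejoined head-to-tail by a Negishi cyclodimerisation. Each half is traced to (R)-Wieland–Miescher ketone, because the cyclopropane C1–C2–C3 and the five-membered ring C1/C3/C4/C5/C10 are together a cyclohexane C10–C1–C2–C3–C4–C5 with one extra C1–C3 bond. The key step forms this bond: in the 4,7-dioxo-Δ5 octalin the C3 enolate of the C4 ketone displaces an equatorial C1 mesylate cis to C14, which closes both rings and sets C1 and C3 in one operation. The precursor is the 1β-mesylate of this ene-dione.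

Key step: step 4

Remark on numbering: lindenane numbering is used for every intermediate (C1 = saturated carbonyl carbon of the starting ketone, C4 = allylic CH2, C5=C6, C7 = enone carbonyl carbon, C10 quaternary, C14 = angular methyl); β is the face of C14.
Remark on a reagent: 4-methoxybenzyl chloromethyl ether (21) is assumed to be purchasable; if not, it is made in one step from (4-methoxybenzyloxy)methyl methyl sulfide and SO2Cl2.
Remark on epimers: compounds 15 and 17–20 are carried as C11 epimer mixtures (C11 is re-enolised in step 12), so their SMILES leave C11 open.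

Step 1
Reactants: 1 (R)-Wieland–Miescher ketone
Product: 2 1β-hydroxy enone (alcohol cis to C14)
Conditions: NaBH4 (0.3 equiv), EtOH, −10 °C
Reagents that add atoms: none
Why: Chemoselective borohydride reduction of the saturated C1 ketone beside the less electrophilic enone; hydride adds anti to the axial C14 methyl, so the equatorial 1β-alcohol (cis to C14) is set at the new stereocentre.

Step 2
Reactants: 2 1β-hydroxy enone; 3 methanesulfonyl chloride
Product: 4 1β-mesyloxy enone
Conditions: MsCl, Et3N, CH2Cl2, 0 °C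
Reagents that add atoms: methanesulfonyl chloride, CS(=O)(=O)Cl
Why: Mesylation (sulfonate ester formation) of the unhindered equatorial alcohol with retention at C1; the leaving group is installed before the oxidation so that no free hydroxyl meets the oxidant and no γ-hydroxy ene-dione has to be handled.

Step 3
Reactants: 4 1β-mesyloxy enone; 5 tert-butyl hydroperoxide
Product: 6 1β-mesyloxy ene-dione (4,7-dioxo-Δ5)
Conditions: Rh2(caprolactamate)4 (1 mol %), t-BuOOH (70 % aq.), ClCH2CH2Cl, 40 °C
Reagents that add atoms: tert-butyl hydroperoxide, CC(C)(C)OO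
Why: Allylic oxidation of an enone γ-methylene to the 1,4-ene-dione by the tert-butylperoxy radical under dirhodium caprolactamate catalysis, a known transformation of steroidal and bicyclic enones; C4 is the only allylic CH2 and the base-free medium leaves the mesylate untouched.

Step 4
Reactants: 6 1β-mesyloxy ene-dione
Product: 8 tricyclic lindenane ene-dione, via potassium C3 enolate 7 (not isolated)
Conditions: KOt-Bu (1.2 equiv), THF/t-BuOH 5:1, 0 °C, 0.02 M
Reagents that add atoms: none
Why: Reversible deprotonation gives the cross-conjugated C3 enolate 7, whose α-face lobe at C3 attacks C1 anti to the equatorial C–OMs bond (W arrangement in the ring A half-chair), an intramolecular SN2 γ-elimination of the type that converts 4-sulfonyloxycyclohexanones into bicyclo[3.1.0]hexan-2-ones. The cyclopropane C1–C2–C3 closes 3-exo-tet, and the same C1–C3 bond contracts six-membered ring A to the cyclopentanone C1/C3/C4/C5/C10, so one bond closes both rings. C1 is inverted, so the 1β-mesylate (cis to C14, from step 1) places C2 on the C14 face and H1 on the opposite face; C3 follows because the new ring fusion can only be cis, and C10 is untouched. Regioselectivity rests on geometry: the C8 enolate forms as well but has no electrophile within reach and is returned to 6 by proton exchange under the equilibrating alkoxide conditions, while E2 loss of mesylate should be slower than the intramolecular closure. Moderate dilution is used to suppress Michael addition of either enolate to the ene-dione.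

Step 5
Reactants: 8 tricyclic lindenane ene-dione; 9 N-phenylbis(trifluoromethanesulfonimide)
Product: 10 C7 enol triflate (4-ketone)
Conditions: LiN(SiMe3)2, THF, −78 °C; then PhNTf2, −78 → 0 °C
Reagents that add atoms: N-phenylbis(trifluoromethanesulfonimide), O=S(=O)(N(c1ccccc1)S(=O)(=O)C(F)(F)F)C(F)(F)F
Why: Kinetic enolisation and O-triflation; C8 carries the only readily removable α-hydrogens of 8 (C3 is a cyclopropane carbon and C6 is vinylic), so one cross-conjugated dienyl triflate should form.

Step 6
Reactants: 10 C7 enol triflate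
Product: 11 4β-alcohol
Conditions: NaBH4, CeCl3·7H2O, MeOH, −78 °C
Reagents that add atoms: none
Why: Luche 1,2-reduction removes the C4 carbonyl, which would otherwise make H7 vinylogously acidic in steps 10 to 14; hydride should enter anti to the cyclopropane methylene and C14 to give the 4β-alcohol, a centre that is erased again in step 15.

Step 7
Reactants: 11 4β-alcohol; 12 tert-butyldimethylsilyl trifluoromethanesulfonate
Product: 13 4β-silyl ether dienyl triflate
Conditions: t-BuMe2SiOTf, 2,6-lutidine, CH2Cl2, −78 → 0 °C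
Reagents that add atoms: tert-butyldimethylsilyl trifluoromethanesulfonate, CC(C)(C)[Si](C)(C)OS(=O)(=O)C(F)(F)F
Why: Silyl ether formation with the triflate reagent, chosen because the 4β-hydroxyl sits on the hindered concave face.

Step 8
Reactants: 13 4β-silyl ether dienyl triflate; 14 methyl 2-bromopropanoate
Product: 15 diene ester (C7–CH(CH3)CO2Me)
Conditions: 14, Zn (activated), THF, rt; then 13, Pd2(dba)3 (2.5 mol %), XPhos, THF, 50 °C
Reagents that add atoms: methyl 2-bromopropanoate, COC(=O)C(C)Br
Why: Palladium-catalysed cross-coupling of a Reformatsky (zinc ester enolate) reagent with an alkenyl triflate, a Negishi-type α-alkenylation, forms the C7–C11 bond; both C11 epimers are carried on because C11 is enolised again in step 12.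

Step 9
Reactants: 15 diene ester; 16 hydrogen peroxide
Product: 18 8α-alcohol, via C8 alkylborane 17 (not isolated)
Conditions: BH3·THF (1.1 equiv), THF, 0 °C; then H2O2, aq. NaOH, 0 °C
Reagents that add atoms: hydrogen peroxide, OO
Why: Hydroboration–oxidation: boron should go to C8, the least hindered alkene carbon of the diene, on the α face anti to the axial C14 methyl, and syn delivery of hydrogen to C7 then places H7 α and the C11 side chain β.

Step 10
Reactants: 18 8α-alcohol
Product: 19 8-ketone (7α-H)
Conditions: Dess–Martin periodinane, NaHCO3, CH2Cl2, 0 °C → rt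
Reagents that add atoms: none
Why: Dess–Martin oxidation of the secondary alcohol under buffered conditions that neither epimerise C7 (its β, pseudo-equatorial side chain is also the thermodynamic arrangement) nor move the C5=C6 bond into conjugation.

Step 11
Reactants: 19 8-ketone
Product: 20 cis-fused γ-lactone
Conditions: LiBH(s-Bu)3, THF, −78 °C → rt
Reagents that add atoms: none
Why: Reduction with the bulky trialkylborohydride from the α side, away from the syn-axial C14 methyl, gives the axial 8β-alkoxide cis to the C7 side chain, which closes onto the ester to the cis-fused γ-lactone, the classical reduction–lactonisation of a 2-substituted cyclohexanone bearing an ester arm; H7 and H8 are both α.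

Step 12
Reactants: 20 cis-fused γ-lactone; 21 4-methoxybenzyl chloromethyl ether
Product: 22 C11-quaternary lactone
Conditions: LiN(i-Pr)2, THF, −78 °C; then 21, −78 → −30 °C
Reagents that add atoms: 4-methoxybenzyl chloromethyl ether, COc1ccc(COCCl)cc1
Why: Alkylation of the enolate of a cis-fused bicyclic γ-lactone on its convex face (the face of H7 and H8, turned away from ring B): the alkoxymethyl group enters on the α side and the methyl stays β, which is the C11 configuration of the target once the lactone carbonyl has become the methyl ester.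

Step 13
Reactants: 22 C11-quaternary lactone
Product: 23 4β-hydroxy lactone
Conditions: Bu4NF, THF, 0 °C
Reagents that add atoms: none
Why: Fluoride-mediated cleavage of the silyl ether; the lactone, the PMB ether and the new quaternary centre are inert.

Step 14
Reactants: 23 4β-hydroxy lactone; 24 potassium hydroxide; 25 iodomethane
Product: 27 diol methyl ester, via potassium carboxylate 26 (not isolated)
Conditions: KOH (1.1 equiv), MeOH/H2O, 0 °C → rt; evaporation; then MeI, DMF, 0 °C
Reagents that add atoms: potassium hydroxide, [K+].[OH-]; iodomethane, CI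
Why: Saponification of the γ-lactone and O-alkylation of the potassium carboxylate with iodomethane under non-acidic conditions should give the hydroxy methyl ester without relactonisation, and the crude diol is oxidised at once.

Step 15
Reactants: 27 diol methyl ester
Product: 28 4,8-diketone (vinylogous β-diketone)
Conditions: Dess–Martin periodinane (3 equiv), NaHCO3, CH2Cl2, 0 °C → rt
Reagents that add atoms: none
Why: Dess–Martin oxidation of the allylic C4 alcohol and of the C8 alcohol gives the vinylogous β-diketone, which closes the way back to the lactone; C7 loses its configuration by enolisation as intended, whereas the quaternary C11 cannot epimerise.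

Step 16
Reactants: 28 4,8-diketone; 9 N-phenylbis(trifluoromethanesulfonimide)
Product: 29 C4 dienyl triflate 8-ketone
Conditions: KN(SiMe3)2, THF, −78 °C; then PhNTf2, −78 → 0 °C
Reagents that add atoms: N-phenylbis(trifluoromethanesulfonimide), O=S(=O)(N(c1ccccc1)S(=O)(=O)C(F)(F)F)C(F)(F)F
Why: O-Triflation of the delocalised dienolate at O4, which is flanked only by H3, whereas O8 is screened by the quaternary C11 on C7; the C4=C5 and C6=C7 bonds of the target are thereby fixed and C9 becomes the only enolisable position.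

Step 17
Reactants: 29 C4 dienyl triflate 8-ketone; 30 2-(phenylsulfonyl)-3-phenyloxaziridine
Product: 31 9α-hydroxy ketone
Conditions: KN(SiMe3)2, THF, −78 °C; then 30, −78 °C
Reagents that add atoms: 2-(phenylsulfonyl)-3-phenyloxaziridine, O=S(=O)(N1OC1c1ccccc1)c1ccccc1
Why: Davis oxidation of the potassium C8 enolate with the N-sulfonyloxaziridine; oxygen should be delivered to C9 anti to the neighbouring axial C14 methyl, giving the 9α-alcohol, which is corrected in steps 18 and 19.

Step 18
Reactants: 31 9α-hydroxy ketone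
Product: 32 8,9-diketone
Conditions: Dess–Martin periodinane, CH2Cl2, 0 °C → rt
Reagents that add atoms: none
Why: Dess–Martin oxidation of the α-ketol to the 8,9-diketone, which cannot enolise because C10 is quaternary and C7 is sp2.

Step 19
Reactants: 32 8,9-diketone
Product: 33 9β-hydroxy ketone
Conditions: NaBH4, MeOH/CH2Cl2, −78 °C
Reagents that add atoms: none
Why: Borohydride reduction of the more electrophilic, non-conjugated C9 carbonyl from the α face, anti to C14 as in step 1, sets the 9β-alcohol cis to C14; this conjugated α-ketol with an equatorial hydroxyl is also the thermodynamically preferred isomer.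

Step 20
Reactants: 33 9β-hydroxy ketone; 34 triethylsilyl trifluoromethanesulfonate
Product: 35 9β-triethylsilyl ether
Conditions: Et3SiOTf, 2,6-lutidine, CH2Cl2, −78 °C
Reagents that add atoms: triethylsilyl trifluoromethanesulfonate, CC[Si](CC)(CC)OS(=O)(=O)C(F)(F)F
Why: Silylation of the hindered secondary alcohol with the silyl triflate, so that no acidic hydrogen is present during sulfonylation and zinc insertion.

Step 21
Reactants: 35 9β-triethylsilyl ether
Product: 36 primary alcohol (C11–CH2OH)
Conditions: DDQ, CH2Cl2/pH 7 buffer, 0 °C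
Reagents that add atoms: none
Why: Oxidative cleavage of the 4-methoxybenzyl ether by DDQ through hydride abstraction, which leaves the electron-poor dienone triflate, the ester and the silyl ether untouched.

Step 22
Reactants: 36 primary alcohol; 37 sodium iodide
Product: 39 neopentyl iodide, via neopentyl triflate 38 (not isolated)
Conditions: Tf2O, 2,6-lutidine, CH2Cl2, −78 °C; then NaI, acetone, rt
Reagents that add atoms: sodium iodide, [Na+].[I-]
Why: Sulfonylation followed by Finkelstein-type substitution; the triflate leaving group compensates for the slow SN2 at the neopentyl carbon, and the vinylogous acyl triflate is not expected to be displaced by iodide at room temperature.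

Step 23
Reactants: 39 neopentyl iodide (two molecules)
Product: 42 9,9'-bis(triethylsilyl) cycloshizukaol A, via alkylzinc iodide 40 (not isolated), via open-chain dimer zinc reagent 41 (not isolated)
Conditions: Zn dust (Me3SiCl, BrCH2CH2Br activation), DMF, rt; then syringe-pump addition to Pd2(dba)3, SPhos, THF, 45 °C, final 0.003 M
Reagents that add atoms: none
Why: Zinc inserts into the β-ester (homoenolate-type) alkyl iodide without touching the alkenyl triflate, and palladium-catalysed Negishi coupling then joins C15 of one molecule to C4 of the other twice, the second time intramolecularly, to close the twelve-membered ring; there is no β-hydrogen at the organometallic carbon, a monomer cannot cyclise on itself because its transoid diene holds C4 and C11 apart, and slow addition at high dilution favours ring closure of the open-chain dimer over chain growth.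

Step 24
Reactants: 42 9,9'-bis(triethylsilyl) cycloshizukaol A
Product: 43 cycloshizukaol A
Conditions: HF·pyridine, pyridine, THF, 0 °C → rt
Reagents that add atoms: none
Why: Fluoride cleavage of both triethylsilyl ethers under buffered conditions that should not epimerise the α-ketols gives the target.

Compound list
1 | (R)-Wieland–Miescher ketone | O=C1CCCC2=CC(=O)CC[C@@]12C | starting material
2 | (4aR,5R)-5-hydroxy-4a-methyl-4,4a,5,6,7,8-hexahydronaphthalen-2(3H)-one; 1β-hydroxy enone, OH cis to C14 | O[C@@H]1CCCC2=CC(=O)CC[C@@]12C | intermediate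
3 | methanesulfonyl chloride | CS(=O)(=O)Cl | starting material
4 | 1β-mesyloxy enone (mesylate of 2) | CS(=O)(=O)O[C@@H]1CCCC2=CC(=O)CC[C@@]12C | intermediate
5 | tert-butyl hydroperoxide | CC(C)(C)OO | starting material
6 | 1β-mesyloxy-4,7-dioxo-Δ5 octalin (ene-dione mesylate, key-step precursor) | CS(=O)(=O)O[C@@H]1CCC(=O)C2=CC(=O)CC[C@@]12C | intermediate
7 | potassium C3 enolate of 6 (C3=C4–O−) | CS(=O)(=O)O[C@@H]1CC=C([O-])C2=CC(=O)CC[C@@]12C.[K+] | intermediate
8 | tricyclic lindenane ene-dione (4,7-dioxo-Δ5; H1 and H3 α, cyclopropane CH2 β) | O=C1C2=CC(=O)CC[C@@]2(C)[C@@H]2C[C@H]12 | intermediate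
9 | N-phenylbis(trifluoromethanesulfonimide) | O=S(=O)(N(c1ccccc1)S(=O)(=O)C(F)(F)F)C(F)(F)F | starting material
10 | C7 enol triflate (C5=C6, C7=C8; 4-ketone) | O=C1C2=CC(OS(=O)(=O)C(F)(F)F)=CC[C@@]2(C)[C@@H]2C[C@H]12 | intermediate
11 | 4β-alcohol of 10 | O[C@@H]1C2=CC(OS(=O)(=O)C(F)(F)F)=CC[C@@]2(C)[C@@H]2C[C@H]12 | intermediate
12 | tert-butyldimethylsilyl trifluoromethanesulfonate | CC(C)(C)[Si](C)(C)OS(=O)(=O)C(F)(F)F | starting material
13 | 4β-tert-butyldimethylsilyl ether of 11 | CC(C)(C)[Si](C)(C)O[C@@H]1C2=CC(OS(=O)(=O)C(F)(F)F)=CC[C@@]2(C)[C@@H]2C[C@H]12 | intermediate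
14 | methyl 2-bromopropanoate (racemic) | COC(=O)C(C)Br | starting material
15 | diene ester, C7–CH(CH3)CO2Me on the C5=C6/C7=C8 diene (C11 epimers) | CC(C)(C)[Si](C)(C)O[C@@H]1C2=CC(C(C)C(=O)OC)=CC[C@@]2(C)[C@@H]2C[C@H]12 | intermediate
16 | hydrogen peroxide | OO | starting material
17 | C8 alkylborane (7α-H, 8α-boryl) | CC(C)(C)[Si](C)(C)O[C@@H]1C2=C[C@H](C(C)C(=O)OC)[C@@H](B)C[C@@]2(C)[C@@H]2C[C@H]12 | intermediate
18 | 8α-alcohol (7α-H, side chain β) | CC(C)(C)[Si](C)(C)O[C@@H]1C2=C[C@H](C(C)C(=O)OC)[C@@H](O)C[C@@]2(C)[C@@H]2C[C@H]12 | intermediate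
19 | 8-ketone (7α-H, C5=C6) | CC(C)(C)[Si](C)(C)O[C@@H]1C2=C[C@H](C(C)C(=O)OC)C(=O)C[C@@]2(C)[C@@H]2C[C@H]12 | intermediate
20 | cis-fused γ-lactone O8–C12(=O)–C11–C7 (7α-H, 8α-H; C11 epimers) | CC(C)(C)[Si](C)(C)O[C@@H]1C2=C[C@H]3[C@@H](C[C@@]2(C)[C@@H]2C[C@H]12)OC(=O)C3C | intermediate
21 | 4-methoxybenzyl chloromethyl ether | COc1ccc(COCCl)cc1 | starting material
22 | C11-quaternary lactone (C11 methyl on the concave face, CH2OPMB on the convex face; C11 as in the target) | CC(C)(C)[Si](C)(C)O[C@@H]1C2=C[C@H]3[C@@H](C[C@@]2(C)[C@@H]2C[C@H]12)OC(=O)[C@]3(C)COCc1ccc(OC)cc1 | intermediate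
23 | 4β-hydroxy lactone | O[C@@H]1C2=C[C@H]3[C@@H](C[C@@]2(C)[C@@H]2C[C@H]12)OC(=O)[C@]3(C)COCc1ccc(OC)cc1 | intermediate
24 | potassium hydroxide | [K+].[OH-] | starting material
25 | iodomethane | CI | starting material
26 | potassium 4β,8β-dihydroxy carboxylate | O[C@@H]1C2=C[C@H]([C@](C)(C(=O)[O-])COCc3ccc(OC)cc3)[C@H](O)C[C@@]2(C)[C@@H]2C[C@H]12.[K+] | intermediate
27 | 4β,8β-diol methyl ester (7α-H) | O[C@@H]1C2=C[C@H]([C@](C)(C(=O)OC)COCc3ccc(OC)cc3)[C@H](O)C[C@@]2(C)[C@@H]2C[C@H]12 | intermediate
28 | 4,8-diketone, vinylogous β-diketone (drawn as the diketo form; C7 enolised in solution) | O=C1C2=CC([C@](C)(C(=O)OC)COCc3ccc(OC)cc3)C(=O)C[C@@]2(C)[C@@H]2C[C@H]12 | intermediate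
29 | C4 dienyl triflate 8-ketone (C4=C5, C6=C7) | O=S(=O)(OC1=C2C=C([C@](C)(C(=O)OC)COCc3ccc(OC)cc3)C(=O)C[C@@]2(C)[C@@H]2C[C@H]12)C(F)(F)F | intermediate
30 | 2-(phenylsulfonyl)-3-phenyloxaziridine (racemic) | O=S(=O)(N1OC1c1ccccc1)c1ccccc1 | starting material
31 | 9α-hydroxy ketone | O=S(=O)(OC1=C2C=C([C@](C)(C(=O)OC)COCc3ccc(OC)cc3)C(=O)[C@@H](O)[C@@]2(C)[C@@H]2C[C@H]12)C(F)(F)F | intermediate
32 | 8,9-diketone | O=S(=O)(OC1=C2C=C([C@](C)(C(=O)OC)COCc3ccc(OC)cc3)C(=O)C(=O)[C@@]2(C)[C@@H]2C[C@H]12)C(F)(F)F | intermediate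
33 | 9β-hydroxy ketone (OH cis to C14) | O=S(=O)(OC1=C2C=C([C@](C)(C(=O)OC)COCc3ccc(OC)cc3)C(=O)[C@H](O)[C@@]2(C)[C@@H]2C[C@H]12)C(F)(F)F | intermediate
34 | triethylsilyl trifluoromethanesulfonate | CC[Si](CC)(CC)OS(=O)(=O)C(F)(F)F | starting material
35 | 9β-triethylsilyl ether (PMB ether) | O=S(=O)(OC1=C2C=C([C@](C)(C(=O)OC)COCc3ccc(OC)cc3)C(=O)[C@H](O[Si](CC)(CC)CC)[C@@]2(C)[C@@H]2C[C@H]12)C(F)(F)F | intermediate
36 | primary alcohol (C11–CH2OH) | O=S(=O)(OC1=C2C=C([C@](C)(C(=O)OC)CO)C(=O)[C@H](O[Si](CC)(CC)CC)[C@@]2(C)[C@@H]2C[C@H]12)C(F)(F)F | intermediate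
37 | sodium iodide | [Na+].[I-] | starting material
38 | neopentyl triflate (C11–CH2OTf) | O=S(=O)(OC1=C2C=C([C@](C)(C(=O)OC)COS(=O)(=O)C(F)(F)F)C(=O)[C@H](O[Si](CC)(CC)CC)[C@@]2(C)[C@@H]2C[C@H]12)C(F)(F)F | intermediate
39 | neopentyl iodide (C11–CH2I; cyclodimerisation monomer) | O=S(=O)(OC1=C2C=C([C@](C)(C(=O)OC)CI)C(=O)[C@H](O[Si](CC)(CC)CC)[C@@]2(C)[C@@H]2C[C@H]12)C(F)(F)F | intermediate
40 | alkylzinc iodide (C11–CH2ZnI) | O=S(=O)(OC1=C2C=C([C@](C)(C(=O)OC)C[Zn]I)C(=O)[C@H](O[Si](CC)(CC)CC)[C@@]2(C)[C@@H]2C[C@H]12)C(F)(F)F | intermediate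
41 | open-chain head-to-tail dimer (one C4–C15 bond; dienyl triflate and alkylzinc iodide termini) | O=S(=O)(OC1=C2C=C([C@](C)(C(=O)OC)CC3=C4C=C([C@](C)(C(=O)OC)C[Zn]I)C(=O)[C@H](O[Si](CC)(CC)CC)[C@@]4(C)[C@@H]4C[C@H]34)C(=O)[C@H](O[Si](CC)(CC)CC)[C@@]2(C)[C@@H]2C[C@H]12)C(F)(F)F | intermediate
42 | 9,9'-bis(triethylsilyl) cycloshizukaol A | COC(=O)[C@]1(C)CC2=C3C=C(C(=O)[C@H](O[Si](CC)(CC)CC)[C@@]3(C)[C@@H]3C[C@H]23)[C@](C)(C(=O)OC)CC2=C3C=C1C(=O)[C@H](O[Si](CC)(CC)CC)[C@@]3(C)[C@@H]1C[C@H]21 | intermediate
43 | cycloshizukaol A | COC(=O)[C@]1(C)CC2=C3C=C(C(=O)[C@H](O)[C@@]3(C)[C@@H]3C[C@H]23)[C@](C)(C(=O)OC)CC2=C3C=C1C(=O)[C@H](O)[C@@]3(C)[C@@H]1C[C@H]21 | target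

Total step count: 24. Longest linear sequence: 24 steps (1 → 43).

Steps most likely to fail

Step 23. Chain growth to open oligomers may outrun closure of the twelve-membered ring, and the homoallylic radical passed through during zinc insertion may undergo a 1,2-vinyl shift. The fallback builds the ring stepwise and sets out from iodide 39 and silyl ether 35. The zinc reagent 40 is added slowly to an excess of 35 under the same palladium catalysis, so that only one C4–C15 bond is made and the open-chain dimer PMB ether F1 results. DDQ then frees the open-chain dimer alcohol F2, and Tf2O followed by NaI gives the open-chain dimer iodide F3. The ring is closed as a separate, purely intramolecular event by nickel-catalysed reductive coupling of the alkyl iodide with the dienyl triflate (NiCl2·dme, 4,4'-di-tert-butyl-2,2'-bipyridine, Mn, dimethylacetamide, high dilution). This comes back to the route at macrocycle 42.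

Step 9. Boron may be delivered to the other alkene of the diene or to both, and the ester may be partly reduced. The fallback forms the C7–C11 bond by enolate alkylation instead of cross-coupling and sets out from triflate 13. Formate reduction (Pd(OAc)2, PPh3, HCO2H, Bu3N) gives the unsubstituted diene F4, whose cis-disubstituted C7=C8 bond is far more reactive than the trisubstituted C5=C6 bond. 9-BBN then H2O2/NaOH gives the 8α-alcohol F5, and Dess–Martin oxidation the β,γ-unsaturated 8-ketone F6. The conjugated dienolate of F6 (LiN(i-Pr)2, THF) is alkylated at C7 with methyl 2-(trifluoromethylsulfonyloxy)propanoate. This comes back to the route at ketone 19 and replaces steps 8 to 10.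

Step 16. Sulfonylation may occur at O8 instead of O4 of the ambident dienolate. The fallback makes the triflate while C8 is still an alcohol and sets out from diol ester 27. MnO2 oxidises only the allylic C4 alcohol to the 8β-hydroxy enone F7, and Et3SiOTf/2,6-lutidine gives the 8β-silyloxy enone F8. γ-Deprotonation at C7 (KN(SiMe3)2) then forms a dienolate with a single oxygen, which PhNTf2 converts into the 8β-silyloxy dienyl triflate F9. HF·pyridine gives the 8β-hydroxy dienyl triflate F10, and Dess–Martin oxidation of this allylic alcohol comes back to the route at dienyl triflate 29.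

Further compounds
F1 | step 23 | open-chain dimer PMB ether | O=S(=O)(OC1=C2C=C([C@](C)(C(=O)OC)CC3=C4C=C([C@](C)(C(=O)OC)COCc5ccc(OC)cc5)C(=O)[C@H](O[Si](CC)(CC)CC)[C@@]4(C)[C@@H]4C[C@H]34)C(=O)[C@H](O[Si](CC)(CC)CC)[C@@]2(C)[C@@H]2C[C@H]12)C(F)(F)F
F2 | step 23 | open-chain dimer alcohol | O=S(=O)(OC1=C2C=C([C@](C)(C(=O)OC)CC3=C4C=C([C@](C)(C(=O)OC)CO)C(=O)[C@H](O[Si](CC)(CC)CC)[C@@]4(C)[C@@H]4C[C@H]34)C(=O)[C@H](O[Si](CC)(CC)CC)[C@@]2(C)[C@@H]2C[C@H]12)C(F)(F)F
F3 | step 23 | open-chain dimer iodide | O=S(=O)(OC1=C2C=C([C@](C)(C(=O)OC)CC3=C4C=C([C@](C)(C(=O)OC)CI)C(=O)[C@H](O[Si](CC)(CC)CC)[C@@]4(C)[C@@H]4C[C@H]34)C(=O)[C@H](O[Si](CC)(CC)CC)[C@@]2(C)[C@@H]2C[C@H]12)C(F)(F)F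
F4 | step 9 | unsubstituted diene (C5=C6, C7=C8; 4β-silyl ether) | CC(C)(C)[Si](C)(C)O[C@@H]1C2=CC=CC[C@@]2(C)[C@@H]2C[C@H]12
F5 | step 9 | 8α-alcohol (C5=C6; 4β-silyl ether) | CC(C)(C)[Si](C)(C)O[C@@H]1C2=CC[C@@H](O)C[C@@]2(C)[C@@H]2C[C@H]12
F6 | step 9 | β,γ-unsaturated 8-ketone (4β-silyl ether) | CC(C)(C)[Si](C)(C)O[C@@H]1C2=CCC(=O)C[C@@]2(C)[C@@H]2C[C@H]12
F7 | step 16 | 8β-hydroxy enone (4-ketone, C5=C6, 7α-H) | O=C1C2=C[C@H]([C@](C)(C(=O)OC)COCc3ccc(OC)cc3)[C@H](O)C[C@@]2(C)[C@@H]2C[C@H]12
F8 | step 16 | 8β-silyloxy enone (triethylsilyl ether of F7) | O=C1C2=C[C@H]([C@](C)(C(=O)OC)COCc3ccc(OC)cc3)[C@H](O[Si](CC)(CC)CC)C[C@@]2(C)[C@@H]2C[C@H]12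
F9 | step 16 | 8β-silyloxy dienyl triflate (C4=C5, C6=C7) | O=S(=O)(OC1=C2C=C([C@](C)(C(=O)OC)COCc3ccc(OC)cc3)[C@H](O[Si](CC)(CC)CC)C[C@@]2(C)[C@@H]2C[C@H]12)C(F)(F)F
F10 | step 16 | 8β-hydroxy dienyl triflate | O=S(=O)(OC1=C2C=C([C@](C)(C(=O)OC)COCc3ccc(OC)cc3)[C@H](O)C[C@@]2(C)[C@@H]2C[C@H]12)C(F)(F)F
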